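**Retrosynthetic overview**

1. The strategy rests on the hexasubstituted benzene ring (C4a, C5, C6, C7, C8, C8a) of the chromane. It is cut at C5–C6 and C7–C8 into a dioxygenated diene C8=C8a(O1)–C4a=C5(OMe)(OSiMe3), held in the chiral dihydropyran ring (O1, C2, C3, C4, C4a, C8a), and the C6–C7 alkyne of a but-2-ynoate, which carries the carboxyl and the methyl group.
2. The diene 17 comes from dihydropyran ester 16 by γ-deprotonation and O-silylation. The (E)-dienyl side chain of 16 comes from the ethynyl group of 13 by hydrozirconation and Negishi coupling, after the acid step.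
3. Dihydropyran 13 comes from cyclodehydration of hydroxy keto ester 12, which is made by C-alkylation of prenylated acetoacetate 3 with iodide 11.
4. Iodide 11 carries the only stereocentre (future C2). It is set by Sharpless epoxidation of allylic alcohol 6, and the epoxy chloride is then converted to the tertiary propargylic alcohol.
5. Ring order: dihydropyran first (step 8), benzene last (step 12), then fluoride cleavage of the ester.

Key step: step 12

Remark: tert-butyl(but-3-yn-1-yloxy)dimethylsilane (4) is taken as a catalogue compound, and the geometry of the ketene acetal C=C(OMe)(OSiMe3) in 17 is left undefined because it does not matter for the cycloaddition.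

**Route**

Step 1
Reactants: 1 methyl acetoacetate; 2 prenyl bromide (1-bromo-3-methylbut-2-ene)
Product: 3 methyl 7-methyl-3-oxooct-6-enoate
Conditions: NaH, THF, 0 °C; n-BuLi, 0 °C; 2, 0 °C → rt; aq. HCl
Reagents that add atoms: none
Why: γ-Alkylation of the acetoacetate dianion, whose more basic terminal carbon displaces the allylic bromide by SN2 at CH2 and leaves the β-keto ester intact; no stereocentre is formed.

Step 2
Reactants: 4 tert-butyl(but-3-yn-1-yloxy)dimethylsilane
Product: 6 (2E)-5-(tert-butyldimethylsilyloxy)-3-methylpent-2-en-1-ol, via alkenyl(dimethyl)alane 5 (not isolated)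
Conditions: Me3Al, Cp2ZrCl2 (0.25 equiv), CH2Cl2, 0 °C → rt; evaporate volatiles; n-BuLi, THF/hexane, −78 → 0 °C; (CH2O)n, rt; aq. Rochelle salt
Reagents that add atoms: trimethylaluminium C[Al](C)C; paraformaldehyde (formaldehyde) C=O
Why: Negishi carboalumination adds CH3 and Al syn across the terminal alkyne with Al on the terminal carbon, and the alkenylalanate is hydroxymethylated with retention, so only the E-trisubstituted alkene should form.

Step 3
Reactants: 6 (2E)-5-(tert-butyldimethylsilyloxy)-3-methylpent-2-en-1-ol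
Product: 7 [(2R,3R)-3-[2-(tert-butyldimethylsilyloxy)ethyl]-3-methyloxiran-2-yl]methanol
Conditions: Ti(OiPr)4 (cat.), D-(−)-diethyl tartrate (cat.), t-BuOOH, 4 Å MS, CH2Cl2, −20 °C
Reagents that add atoms: tert-butyl hydroperoxide CC(C)(C)OO
Why: Sharpless asymmetric epoxidation of a geraniol-type E-allylic alcohol; the titanium–D-(−)-tartrate catalyst should deliver oxygen to the face that gives the (2R,3R)-epoxide (mirror image of the geraniol/L-(+)-tartrate outcome), and the quaternary epoxide carbon becomes C2 of the target.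

Step 4
Reactants: 7 [(2R,3R)-3-[2-(tert-butyldimethylsilyloxy)ethyl]-3-methyloxiran-2-yl]methanol
Product: 8 (2S,3R)-3-[2-(tert-butyldimethylsilyloxy)ethyl]-2-(chloromethyl)-3-methyloxirane
Conditions: PPh3, CCl4, NaHCO3, reflux
Reagents that add atoms: carbon tetrachloride ClC(Cl)(Cl)Cl
Why: Appel chlorination replaces the primary hydroxyl under buffered neutral conditions without opening the epoxide or cleaving the silyl ether; no stereocentre is touched (the C2 descriptor changes only through CIP priority).

Step 5
Reactants: 8 (2S,3R)-3-[2-(tert-butyldimethylsilyloxy)ethyl]-2-(chloromethyl)-3-methyloxirane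
Product: 10 (3R)-3-methylpent-4-yne-1,3-diol, via silyl-protected alkynol 9 (not isolated)
Conditions: n-BuLi (3.2 equiv), THF, −40 → −20 °C; then MeOH, 2 M aq. HCl, rt; NaHCO3
Reagents that add atoms: none
Why: Base-induced double elimination of a 2,3-epoxy chloride (deprotonation at CH2Cl with epoxide opening to the chlorovinyl alkoxide, then dehydrochlorination to the acetylide) never breaks the tertiary C–O bond, so the configuration is retained, and dilute methanolic HCl then cleaves the primary silyl ether without ionising the propargylic carbinol.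

Step 6
Reactants: 10 (3R)-3-methylpent-4-yne-1,3-diol
Product: 11 (3R)-5-iodo-3-methylpent-1-yn-3-ol
Conditions: PPh3, I2, imidazole, CH2Cl2, 0 °C
Reagents that add atoms: iodine II
Why: Appel-type iodination is selective for the primary hydroxyl because the hindered tertiary propargylic alcohol is not displaced as an alkoxyphosphonium ion at a useful rate.

Step 7
Reactants: 3 methyl 7-methyl-3-oxooct-6-enoate; 11 (3R)-5-iodo-3-methylpent-1-yn-3-ol
Product: 12 methyl 2-[(3R)-3-hydroxy-3-methylpent-4-yn-1-yl]-7-methyl-3-oxooct-6-enoate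
Conditions: 3 (1.5 equiv), NaH (1.4 equiv), THF/DMF, 0 °C; then 11, 50 °C
Reagents that add atoms: none
Why: SN2 C-alkylation of the β-keto ester sodium enolate by the primary iodide; the enolate is too weak a base to deprotonate the tertiary alcohol, and the new α-stereocentre forms as an epimer mixture that becomes sp2 in step 8.

Step 8
Reactants: 12 methyl 2-[(3R)-3-hydroxy-3-methylpent-4-yn-1-yl]-7-methyl-3-oxooct-6-enoate
Product: 13 methyl (6R)-6-ethynyl-6-methyl-2-(4-methylpent-3-en-1-yl)-5,6-dihydro-4H-pyran-3-carboxylate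
Conditions: PPTS (cat.), PhH, reflux, Dean–Stark (4 Å MS)
Reagents that add atoms: none
Why: Acid-catalysed cyclodehydration (six-membered hemiketal, then loss of water) gives the conjugated cyclic β-alkoxy acrylate, and the mild pyridinium acid should not ionise the tertiary propargylic C–O bond, so C6 keeps its configuration.

Step 9
Reactants: 13 methyl (6R)-6-ethynyl-6-methyl-2-(4-methylpent-3-en-1-yl)-5,6-dihydro-4H-pyran-3-carboxylate; 14 1-bromo-2-methylprop-1-ene
Product: 16 methyl (6R)-6-methyl-6-[(1E)-4-methylpenta-1,3-dien-1-yl]-2-(4-methylpent-3-en-1-yl)-5,6-dihydro-4H-pyran-3-carboxylate, via alkenylzirconocene chloride 15 (not isolated)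
Conditions: Cp2Zr(H)Cl (1.3 equiv), THF, rt; then ZnCl2 (1.3 equiv), 14, Pd(PPh3)4 (5 mol %), rt
Reagents that add atoms: none
Why: Hydrozirconation with the Schwartz reagent is syn and puts Zr on the terminal carbon, and zinc-assisted Negishi cross-coupling with the alkenyl bromide proceeds with retention to give the (E)-diene; the ester, enol ether and trisubstituted alkene should be inert at room temperature.

Step 10
Reactants: 16 methyl (6R)-6-methyl-6-[(1E)-4-methylpenta-1,3-dien-1-yl]-2-(4-methylpent-3-en-1-yl)-5,6-dihydro-4H-pyran-3-carboxylate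
Product: 17 (2Z,6R)-3-[methoxy(trimethylsilyloxy)methylidene]-6-methyl-6-[(1E)-4-methylpenta-1,3-dien-1-yl]-2-(4-methylpent-3-en-1-ylidene)oxane
Conditions: LDA (1.15 equiv), THF, −78 °C; TMSCl, −78 → 0 °C; pentane, filtration; used crude
Reagents that add atoms: chlorotrimethylsilane C[Si](C)(C)Cl
Why: Kinetic γ-deprotonation of the β-alkoxy enoate (vinylogous ester enolisation, as used for 1-alkoxy-1-siloxy-3-alkoxy dienes) and O-silylation of the lithium dienolate give the vinylketene acetal, and allylic 1,3-strain against the C(OMe)(OSiMe3) terminus should place the chain of the new exocyclic alkene on the O1 side (Z, outward).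

Step 11
Reactants: 18 but-2-ynoic acid; 19 2-(trimethylsilyl)ethanol
Product: 20 2-(trimethylsilyl)ethyl but-2-ynoate
Conditions: DCC, DMAP (5 mol %), CH2Cl2, −20 → 0 °C
Reagents that add atoms: none
Why: Steglich esterification at low temperature, where carbodiimide activation of the acid outpaces conjugate addition of DMAP to the ynoate.

Step 12
Reactants: 17 (2Z,6R)-3-[methoxy(trimethylsilyloxy)methylidene]-6-methyl-6-[(1E)-4-methylpenta-1,3-dien-1-yl]-2-(4-methylpent-3-en-1-ylidene)oxane; 20 2-(trimethylsilyl)ethyl but-2-ynoate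
Product: 23 2-(trimethylsilyl)ethyl (2R)-5-hydroxy-2,7-dimethyl-2-[(1E)-4-methylpenta-1,3-dien-1-yl]-8-(3-methylbut-2-en-1-yl)chromane-6-carboxylate, via cyclohexa-1,4-diene cycloadduct 21 (not isolated), via cyclohexadienone 22 (not isolated)
Conditions: 20 (3 equiv), toluene (2 M), 90 °C, sealed tube; then SiO2
Reagents that add atoms: none
Why: The electron-rich diene C8=C8a–C4a=C5 of 17, held s-cis by its two exocyclic double bonds on adjacent ring carbons, should undergo a normal-demand, asynchronous [4+2] cycloaddition with ynoate 20, in which the most nucleophilic terminus C8 bonds to the β-carbon (future C7, bearing CH3) and the ketene acetal carbon C5 bonds to the α-carbon (future C6, bearing the ester). The closest known reaction type is the benzannulation of 1-alkoxy-1-siloxy-3-oxy dienes with acetylenic esters to salicylates and resorcylates, here with a ring-embedded, terminally substituted diene. The benzene ring is closed by this intermolecular Diels–Alder cycloaddition (bonds C5–C6 and C7–C8), after which ketal 21 expels MeOSiMe3 to dienone 22 and this tautomerises through loss of the C8 proton to the C5 phenol. No stereocentre is created that survives, since C8 of 21 becomes aromatic, and the quaternary C2 is a remote spectator that cannot epimerise. The step needs regioselectivity, which the electron push of the acetal oxygens and O1 toward C8 against the polarised ynoate should secure, and it needs the ring diene to react in preference to the side-chain diene, which follows from the enforced s-cis geometry of the former and the cis-terminal methyl that disfavours the s-cis conformer of the latter. The outward (Z) position of the C8 substituent keeps that terminus accessible.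

Step 13
Reactants: 23 2-(trimethylsilyl)ethyl (2R)-5-hydroxy-2,7-dimethyl-2-[(1E)-4-methylpenta-1,3-dien-1-yl]-8-(3-methylbut-2-en-1-yl)chromane-6-carboxylate
Product: 24 (2R)-5-hydroxy-2,7-dimethyl-2-[(1E)-4-methylpenta-1,3-dien-1-yl]-8-(3-methylbut-2-en-1-yl)chromane-6-carboxylic acid
Conditions: TBAF (3 equiv), THF, 0 °C → rt; then cold 0.5 M aq. HCl to pH 3
Reagents that add atoms: none
Why: Fluoride-induced fragmentation (β-elimination) of the 2-(trimethylsilyl)ethyl ester gives ethylene, Me3SiF and the carboxylate under non-hydrolytic, non-acidic conditions that should spare the hindered salicylate, the tertiary dienylic aryl ether and the C2 stereocentre.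

**Compound list**

1 | methyl acetoacetate | COC(=O)CC(C)=O | starting material
2 | prenyl bromide (1-bromo-3-methylbut-2-ene) | CC(C)=CCBr | starting material
3 | methyl 7-methyl-3-oxooct-6-enoate | COC(=O)CC(=O)CCC=C(C)C | intermediate
4 | tert-butyl(but-3-yn-1-yloxy)dimethylsilane | C#CCCO[Si](C)(C)C(C)(C)C | starting material
5 | (E)-[4-(tert-butyldimethylsilyloxy)-2-methylbut-1-en-1-yl]dimethylalane | C/C(CCO[Si](C)(C)C(C)(C)C)=C\[Al](C)C | intermediate (not isolated)
6 | (2E)-5-(tert-butyldimethylsilyloxy)-3-methylpent-2-en-1-ol | C/C(CCO[Si](C)(C)C(C)(C)C)=C\CO | intermediate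
7 | [(2R,3R)-3-[2-(tert-butyldimethylsilyloxy)ethyl]-3-methyloxiran-2-yl]methanol | OC[C@H]1O[C@]1(C)CCO[Si](C)(C)C(C)(C)C | intermediate
8 | (2S,3R)-3-[2-(tert-butyldimethylsilyloxy)ethyl]-2-(chloromethyl)-3-methyloxirane | ClC[C@H]1O[C@]1(C)CCO[Si](C)(C)C(C)(C)C | intermediate
9 | (3R)-5-(tert-butyldimethylsilyloxy)-3-methylpent-1-yn-3-ol | C#C[C@@](O)(C)CCO[Si](C)(C)C(C)(C)C | intermediate (not isolated)
10 | (3R)-3-methylpent-4-yne-1,3-diol | C#C[C@@](O)(C)CCO | intermediate
11 | (3R)-5-iodo-3-methylpent-1-yn-3-ol | C#C[C@@](O)(C)CCI | intermediate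
12 | methyl 2-[(3R)-3-hydroxy-3-methylpent-4-yn-1-yl]-7-methyl-3-oxooct-6-enoate (C2 epimers) | C#C[C@@](O)(C)CCC(C(=O)OC)C(=O)CCC=C(C)C | intermediate
13 | methyl (6R)-6-ethynyl-6-methyl-2-(4-methylpent-3-en-1-yl)-5,6-dihydro-4H-pyran-3-carboxylate | C#C[C@@]1(C)CCC(C(=O)OC)=C(CCC=C(C)C)O1 | intermediate
14 | 1-bromo-2-methylprop-1-ene | CC(C)=CBr | starting material
15 | (E)-alkenylzirconocene chloride of 13 (Cp drawn σ-bonded) | Cl[Zr](/C=C/[C@@]1(C)CCC(C(=O)OC)=C(CCC=C(C)C)O1)(C1C=CC=C1)C1C=CC=C1 | intermediate (not isolated)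
16 | methyl (6R)-6-methyl-6-[(1E)-4-methylpenta-1,3-dien-1-yl]-2-(4-methylpent-3-en-1-yl)-5,6-dihydro-4H-pyran-3-carboxylate | CC(C)=C/C=C/[C@@]1(C)CCC(C(=O)OC)=C(CCC=C(C)C)O1 | intermediate
17 | (2Z,6R)-3-[methoxy(trimethylsilyloxy)methylidene]-6-methyl-6-[(1E)-4-methylpenta-1,3-dien-1-yl]-2-(4-methylpent-3-en-1-ylidene)oxane | CC(C)=C/C=C/[C@@]1(C)CCC(=C(OC)O[Si](C)(C)C)/C(=C/CC=C(C)C)O1 | intermediate
18 | but-2-ynoic acid | CC#CC(=O)O | starting material
19 | 2-(trimethylsilyl)ethanol | C[Si](C)(C)CCO | starting material
20 | 2-(trimethylsilyl)ethyl but-2-ynoate | CC#CC(=O)OCC[Si](C)(C)C | intermediate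
21 | 2-(trimethylsilyl)ethyl (2R)-5-methoxy-2,7-dimethyl-2-[(1E)-4-methylpenta-1,3-dien-1-yl]-8-(3-methylbut-2-en-1-yl)-5-(trimethylsilyloxy)-3,4,5,8-tetrahydro-2H-chromene-6-carboxylate (C8 epimers) | CC(C)=C/C=C/[C@@]1(C)CCC2=C(O1)C(CC=C(C)C)C(C)=C(C(=O)OCC[Si](C)(C)C)C2(OC)O[Si](C)(C)C | intermediate (not isolated)
22 | 2-(trimethylsilyl)ethyl (2R)-2,7-dimethyl-2-[(1E)-4-methylpenta-1,3-dien-1-yl]-8-(3-methylbut-2-en-1-yl)-5-oxo-3,4,5,8-tetrahydro-2H-chromene-6-carboxylate | CC(C)=C/C=C/[C@@]1(C)CCC2=C(O1)C(CC=C(C)C)C(C)=C(C(=O)OCC[Si](C)(C)C)C2=O | intermediate (not isolated)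
23 | 2-(trimethylsilyl)ethyl (2R)-5-hydroxy-2,7-dimethyl-2-[(1E)-4-methylpenta-1,3-dien-1-yl]-8-(3-methylbut-2-en-1-yl)chromane-6-carboxylate | CC(C)=C/C=C/[C@@]1(C)CCc2c(O)c(C(=O)OCC[Si](C)(C)C)c(C)c(CC=C(C)C)c2O1 | intermediate
24 | (2R)-5-hydroxy-2,7-dimethyl-2-[(1E)-4-methylpenta-1,3-dien-1-yl]-8-(3-methylbut-2-en-1-yl)chromane-6-carboxylic acid | CC(C)=C/C=C/[C@@]1(C)CCc2c(O)c(C(=O)O)c(C)c(CC=C(C)C)c2O1 | target

**Step count**

Total: 13 steps. Longest linear sequence: 11 steps (steps 2–10, 12, 13, from compound 4).

**Steps most likely to fail**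

Step 12 (benzannulation). The cycloaddition between the tetrasubstituted ring diene and the β-methyl ynoate may be slow. Heating then allows a thermal [3,3] ring expansion of the allyl vinyl ether unit C8=C8a–O1–C2–C1'=C2', or protodesilylation of the ketene acetal back to 16, to compete. Fallback, setting out from 17 and returning at 23: the ynoate is replaced by the more reactive allenoate of the same oxidation level. But-3-ynoic acid is esterified with 19 (DCC, CH2Cl2) to 2-(trimethylsilyl)ethyl but-3-ynoate F1, which is isomerised with catalytic Et3N to 2-(trimethylsilyl)ethyl buta-2,3-dienoate F2. Its activated 2,3-double bond should add to 17 at 25–60 °C with the same orientation (C8 to the central allene carbon) to give the 7-methylidene cycloadduct F3. Loss of MeOSiMe3 and DBU-mediated migration of the exocyclic double bond into the ring would aromatise F3 to 23.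

Step 9 (hydrozirconation/Negishi coupling). Pd(0) may ionise the tertiary propargylic or dienylic C–O bond, whose vinylogous carbonate oxygen is a leaving group, causing ring opening or loss of enantiopurity, and the hindered alkenyl bromide may couple sluggishly. Fallback, setting out from 13 and returning at 16: hydrozirconation followed by iodinolysis (Cp2Zr(H)Cl, then I2) gives methyl (6R)-6-[(E)-2-iodoethenyl]-6-methyl-2-(4-methylpent-3-en-1-yl)-5,6-dihydro-4H-pyran-3-carboxylate F4. This is coupled with tributyl(2-methylprop-1-en-1-yl)stannane in a palladium-free, copper(I) thiophene-2-carboxylate-mediated Stille-type reaction (NMP, 0 °C) to give 16.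

Step 8 (cyclodehydration). Dehydration of the hindered tertiary hemiketal may stall, or the acid may trigger lactonisation onto the methyl ester or Meyer–Schuster-type rearrangement of the ethynyl carbinol. Fallback, setting out from 12 and returning at 13: the ring is closed under basic conditions by addition–elimination. O-Phosphorylation of the keto ester enolate (NaH, 1 equiv, ClP(O)(OEt)2, THF, 0 °C) gives the enol phosphate methyl 3-(diethoxyphosphoryloxy)-2-[(3R)-3-hydroxy-3-methylpent-4-yn-1-yl]-7-methylocta-2,6-dienoate F5. t-BuOK (THF, 0 °C) then generates the tertiary alkoxide, which adds to the β-carbon and expels diethyl phosphate to give 13.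

**Further compounds**

F1 | step 12 | 2-(trimethylsilyl)ethyl but-3-ynoate | C#CCC(=O)OCC[Si](C)(C)C
F2 | step 12 | 2-(trimethylsilyl)ethyl buta-2,3-dienoate | C=C=CC(=O)OCC[Si](C)(C)C
F3 | step 12 | 2-(trimethylsilyl)ethyl (2R)-5-methoxy-2-methyl-7-methylidene-2-[(1E)-4-methylpenta-1,3-dien-1-yl]-8-(3-methylbut-2-en-1-yl)-5-(trimethylsilyloxy)-3,4,5,6,7,8-hexahydro-2H-chromene-6-carboxylate | CC(C)=C/C=C/[C@@]1(C)CCC2=C(O1)C(CC=C(C)C)C(=C)C(C(=O)OCC[Si](C)(C)C)C2(OC)O[Si](C)(C)C
F4 | step 9 | methyl (6R)-6-[(E)-2-iodoethenyl]-6-methyl-2-(4-methylpent-3-en-1-yl)-5,6-dihydro-4H-pyran-3-carboxylate | I/C=C/[C@@]1(C)CCC(C(=O)OC)=C(CCC=C(C)C)O1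
F5 | step 8 | methyl 3-(diethoxyphosphoryloxy)-2-[(3R)-3-hydroxy-3-methylpent-4-yn-1-yl]-7-methylocta-2,6-dienoate | C#C[C@@](O)(C)CCC(C(=O)OC)=C(CCC=C(C)C)OP(=O)(OCC)OCC
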